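The runs were generated by integration with made-up constants, and the scatter is random.

The autumn flask needs one decision: whether 0.0170 M of J and 31 min of stirring is the right pairing, because E is not stable.

all flasks: G 0.250 M; X 0.625 M
- midnight: J 0.00500 M
- summer: J 0.0100 M
- autumn: J 0.0170 M; time 31 min

| run | time / min | [E] / M |
|---|---|---|
| midnight run | 1.2 | 0.0077 |
| midnight run | 2.4 | 0.0183 |
| midnight run | 4.5 | 0.0376 |
| midnight run | 8.6 | 0.0573 |
| midnight run | 16 | 0.0889 |
| midnight run | 31 | 0.1208 |
| summer run | 1.2 | 0.0197 |
| summer run | 2.4 | 0.0333 |
| summer run | 4.5 | 0.0594 |
| summer run | 8.6 | 0.1016 |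
| summer run | 16 | 0.1430 |
| summer run | 31 | 0.1554 |

(each reading ± 0.002 M)

* order of the initial rate in [J], near the charge of the midnight run, the rate being that where two percent of its G are E
* E in the autumn run at 31 min, as a share of the G charged
* which of these the readings show (the catalyst dies by itself / nothing beyond the main steps / the product decays)

- Overall: G + X -> E, with J as catalyst.
- Constant volume, constant temperature.
- "The second partner" is X.
- An order is taken over about fifteen percent of the charge, up and down.

G, at 0.250 M, is charged in less than the 0.625 M of X, so it is the limiting reagent and its balance governs: G charged = G left + E + whatever E has become.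

**First setting, J.** By hand, treat G as pseudo-first-order with constant λ, where λ = ln(G₀/(G₀ − E))/t at 8.6 min, ignoring loss so far. If λ follows J, the order is near one. The readings give:

λ(midnight) = 0.0303 min⁻¹, λ(summer) = 0.0606 min⁻¹

order in J = 1.00

So the autumn flask gets λ = 0.103 min⁻¹.

**Second setting, time.** Between 16 min and 31 min the summer flask gained 0.0124 M of E, yet λ says it turned more than that, 0.0566 M of G. The balance therefore defines the loss constant k_d, the G turned but not found as E, per unit of E-time:

k_d = 0.0197 min⁻¹

The midnight readings give 0.0155 min⁻¹. That closeness points to decay of E; a wide gap between the two runs would have spoken against it.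

For the autumn flask, the reckoning here gives:

E/G₀ = λ/(λ − k_d) · (exp(−k_d t) − exp(−λ t)) = 62.0%

By this reckoning the peak of the autumn flask comes at ln(λ/k_d)/(λ − k_d) = 19.8 min, earlier than the time asked.

The forecast gave order 0.95, 67% and "the product decays", holding that “The loss instead tracks” E, and its yield stands above the reckoning here.

The simulation gives order 1.0, 64.1% (2.1 percentage points above the reckoning here) and "the product decays".

    J + G → Jo + L (8.460 M⁻¹ min⁻¹)
    Jo + X → E + J (13.32 M⁻¹ min⁻¹)
    E → Qi (0.01866 min⁻¹)

In the autumn flask J took up G to give Jo, and Jo met X to give E and J again; at the charge Jo went on at 8.33 min⁻¹ per Jo, faster than J took up G at 2.12 min⁻¹ per J. E→Qi, with its constant 0.0187 min⁻¹ against the k_d of 0.0197 min⁻¹ read from the summer readings, ran alongside from the first E onward, and at 31 min the autumn flask held E at 64.1% of the G charged, going to Qi at 0.00299 M min⁻¹.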